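## Retrosynthetic overview

1. Pterocarpan numbering is used. Ring A is the oxygenated arene C1–C4a/C11b, ring B the pyran (O5, C6, C6a, C11a), ring C the dihydrofuran (O11), ring D the methoxy arene C6b–C10a, and ring E the dimethyldihydropyran on O–C1/C2.
2. Ring B is opened last at O5–C6 (Mitsunobu). This leads back to a cis-2-aryl-3-(hydroxymethyl)-2,3-dihydrobenzofuran and its C6 ester.
3. Ring C is opened at C6a–C11a. An enantioselective rhodium carbene 1,5 C–H insertion of an achiral aryldiazoacetate makes this bond, ring C and both stereocentres at once.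
4. Enabling feature: C11a–H lies between O11 and ring A, which carries oxygen at C1, C3 and C4a (both ortho positions and the para position of C11b). It is therefore the most hydridic C–H bond, and it sits 1,5 to C6a across O11–C10a–C6b of ring D.
5. The diazo ester comes from O11–C11a (Mitsunobu) and C6a–C6b (Pd coupling of an aryl iodide with ethyl diazoacetate). Ring order: E (isoprene annulation of phloroglucinol), then C, then B.

Key step: step 8

Assumption: the sense of induction of Rh2(R-PTTL)4 (dirhodium tetrakis[N-phthaloyl-(R)-tert-leucinate]) is extrapolated from simpler 2-(benzyloxy)phenyldiazoacetates; if the mirror-image ester formed, the catalyst made from (S)-tert-leucine would be used instead.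

## Route

Step 1
Reactants: 1 phloroglucinol; 2 isoprene
Product: 4 2,2-dimethylchroman-5,7-diol, via 2-prenylphloroglucinol 3 (not isolated)
Conditions: Amberlyst 15, THF–heptane, 65 °C, 1 in excess
Reagents that add atoms: none
Why: Acid-catalysed Friedel-Crafts prenylation followed by Markovnikov hydroalkoxylation of the prenyl alkene by a flanking hydroxyl (chroman annulation); the threefold symmetry of 1 allows only one mono-annulated product, and the excess of 1 holds back a second annulation.

Step 2
Reactants: 4 2,2-dimethylchroman-5,7-diol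
Product: 5 5,7-bis(tert-butyldimethylsilyloxy)-2,2-dimethylchroman
Conditions: TBSCl (2.4 equiv), imidazole, DMF, rt
Reagents that add atoms: tert-butyldimethylsilyl chloride (TBSCl), CC(C)(C)[Si](C)(C)Cl
Why: Imidazole-promoted silylation of both phenols; fluoride-labile groups are chosen because the later benzylic C11a–O11 bond would tolerate neither acid nor hydrogenolysis.

Step 3
Reactants: 5 5,7-bis(tert-butyldimethylsilyloxy)-2,2-dimethylchroman
Product: 6 8-bromo-5,7-bis(tert-butyldimethylsilyloxy)-2,2-dimethylchroman
Conditions: NBS (1.0 equiv), CH2Cl2, −78 °C to 0 °C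
Reagents that add atoms: N-bromosuccinimide (NBS), O=C1CCC(=O)N1Br
Why: Electrophilic aromatic bromination; chroman C6 lies between two bulky silyl ethers whereas C8 is flanked by one silyl ether and the tied-back ring oxygen, the same steric bias that directs NBS to C8 of 5,7-di-O-protected flavans.

Step 4
Reactants: 6 8-bromo-5,7-bis(tert-butyldimethylsilyloxy)-2,2-dimethylchroman
Product: 8 5,7-bis(tert-butyldimethylsilyloxy)-2,2-dimethylchroman-8-carbaldehyde, via aryllithium 7 (not isolated)
Conditions: n-BuLi, THF, −78 °C; DMF, −78 °C; H2O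
Reagents that add atoms: N,N-dimethylformamide (DMF), CN(C)C=O
Why: Bromine–lithium exchange and formylation with DMF (Bouveault aldehyde synthesis) fix the future C11a at chroman C8, and exchange and trapping at −78 °C should outrun O-to-C silyl migration.

Step 5
Reactants: 8 5,7-bis(tert-butyldimethylsilyloxy)-2,2-dimethylchroman-8-carbaldehyde
Product: 9 [5,7-bis(tert-butyldimethylsilyloxy)-2,2-dimethylchroman-8-yl]methanol
Conditions: i-Bu2AlH, CH2Cl2, −78 °C; aq potassium sodium tartrate
Reagents that add atoms: none
Why: Hydride reduction of the aldehyde; the aluminium alkoxide formed at low temperature is too weak a nucleophile to pull the neighbouring silyl group from the phenolic onto the benzylic oxygen.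

Step 6
Reactants: 9 [5,7-bis(tert-butyldimethylsilyloxy)-2,2-dimethylchroman-8-yl]methanol; 10 2-iodo-5-methoxyphenol
Product: 11 8-[(2-iodo-5-methoxyphenoxy)methyl]-5,7-bis(tert-butyldimethylsilyloxy)-2,2-dimethylchroman
Conditions: PPh3, DIAD, toluene, 0 °C to rt
Reagents that add atoms: none
Why: Mitsunobu etherification of a primary benzylic alcohol with an acidic phenol forms O11–C11a under neutral conditions and avoids an ionisation-prone trioxygenated benzyl halide.

Step 7
Reactants: 11 8-[(2-iodo-5-methoxyphenoxy)methyl]-5,7-bis(tert-butyldimethylsilyloxy)-2,2-dimethylchroman; 12 ethyl diazoacetate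
Product: 13 ethyl 2-diazo-2-[2-{[5,7-bis(tert-butyldimethylsilyloxy)-2,2-dimethylchroman-8-yl]methoxy}-4-methoxyphenyl]acetate
Conditions: Pd(PPh3)4 (5 mol %), Ag2CO3 (0.5 equiv), Et3N, toluene, rt
Reagents that add atoms: none
Why: Palladium-catalysed cross-coupling of an aryl iodide with the C–H bond of a diazoacetate with retention of the diazo group (oxidative addition to zerovalent palladium, silver-assisted iodide abstraction, base-mediated palladation of 12, reductive elimination at rt before nitrogen is lost) forms C6a–C6b.

Step 8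
Reactants: 13 ethyl 2-diazo-2-[2-{[5,7-bis(tert-butyldimethylsilyloxy)-2,2-dimethylchroman-8-yl]methoxy}-4-methoxyphenyl]acetate
Product: 15 ethyl (2S,3R)-2-[5,7-bis(tert-butyldimethylsilyloxy)-2,2-dimethylchroman-8-yl]-6-methoxy-2,3-dihydrobenzofuran-3-carboxylate (cis), via rhodium carbene 14 (not isolated)
Conditions: Rh2(R-PTTL)4 (2 mol %), 4 Å molecular sieves, toluene, −60 °C, slow addition of 13
Reagents that add atoms: none
Why: Rh2(R-PTTL)4 expels N2 from 13 to give the donor/acceptor carbene 14 at C6a, whose empty orbital takes up the C11a–H bond in a hydride-transfer-like three-centre transition state, so that C6a–C11a and C6a–H form in one event and the catalyst is released. The closest known reaction type is the enantioselective intramolecular 1,5 C–H insertion of 2-(benzyloxy)phenyldiazoacetates to cis-2-aryl-2,3-dihydrobenzofuran-3-carboxylates with dirhodium tetrakis(N-phthaloyl amino acid carboxylate) catalysts. Ring C closes as a five-membered ring in the 1,5-insertion mode (C6a, C6b, C10a, O11, C11a), the only ring size that the rigid ortho tether of ring D allows. C6a and C11a are created together: the pocket formed by the four N-phthaloyl-tert-leucinate ligands leaves one face of the carbene open and so fixes the absolute sense, and the cis relation follows because ring A turns away from the ligand wall while the C–H bond is delivered, which puts it on the same face of the new ring as the ester. The step needs site selectivity for C11a–H over the ester ethyl, silyl methyl and ring E methylene C–H bonds, secured by the double activation through O11 and oxygen-rich ring A and by the 1,5 geometry, and chemoselectivity over cyclopropanation or alkylation of the arenes and over carbene dimerisation, secured by the blocked ortho positions C1 and C4a, by silyl instead of alkyl ethers on ring A, and by slow addition at low temperature. In one operation a precursor without any stereocentre gains the central, most hindered C–C bond, ring C and both stereocentres of the target.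

Step 9
Reactants: 15 ethyl (2S,3R)-2-[5,7-bis(tert-butyldimethylsilyloxy)-2,2-dimethylchroman-8-yl]-6-methoxy-2,3-dihydrobenzofuran-3-carboxylate
Product: 16 {(2S,3S)-2-[5,7-bis(tert-butyldimethylsilyloxy)-2,2-dimethylchroman-8-yl]-6-methoxy-2,3-dihydrobenzofuran-3-yl}methanol
Conditions: i-Bu2AlH (3 equiv), CH2Cl2, −78 °C to −20 °C; aq potassium sodium tartrate
Reagents that add atoms: none
Why: Ester-to-alcohol reduction with a non-basic hydride avoids enolisation, so the kinetic cis configuration at C6a is kept (the descriptor changes from R to S only through the priority change at C6) and is no longer epimerisable afterwards.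

Step 10
Reactants: 16 {(2S,3S)-2-[5,7-bis(tert-butyldimethylsilyloxy)-2,2-dimethylchroman-8-yl]-6-methoxy-2,3-dihydrobenzofuran-3-yl}methanol
Product: 17 8-[(2S,3S)-3-(hydroxymethyl)-6-methoxy-2,3-dihydrobenzofuran-2-yl]-2,2-dimethylchroman-5,7-diol
Conditions: Bu4NF (2.2 equiv), AcOH (2.2 equiv), THF, 0 °C
Reagents that add atoms: none
Why: Fluoride-mediated cleavage of both aryl silyl ethers; the acetic acid buffer keeps the phenols protonated, so ring C is not opened through a quinone methide of ring A.

Step 11
Reactants: 17 8-[(2S,3S)-3-(hydroxymethyl)-6-methoxy-2,3-dihydrobenzofuran-2-yl]-2,2-dimethylchroman-5,7-diol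
Product: 18 (6aS,11aS)-3-hydroxy-9-methoxypterocarpan with a 2,2-dimethyl-3,4-dihydro-2H-pyran ring fused through O at C1 and CH2 at C2 (CNP0207547.1)
Conditions: PPh3, DIAD, THF (0.01 M), 0 °C to rt
Reagents that add atoms: none
Why: Intramolecular Mitsunobu etherification (6-exo-tet) closes ring B at O5–C6; only the C4a hydroxyl can reach the primary carbon, which the cis geometry holds next to ring A, and neither stereocentre takes part, so the C3 hydroxyl stays free and the cis fusion is retained.

## Compound list

1 | phloroglucinol | Oc1cc(O)cc(O)c1 | starting material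
2 | isoprene | C=CC(C)=C | starting material
3 | 2-prenylphloroglucinol | CC(C)=CCc1c(O)cc(O)cc1O | intermediate
4 | 2,2-dimethylchroman-5,7-diol | CC1(C)CCc2c(O)cc(O)cc2O1 | intermediate
5 | 5,7-bis(tert-butyldimethylsilyloxy)-2,2-dimethylchroman | CC1(C)CCc2c(O[Si](C)(C)C(C)(C)C)cc(O[Si](C)(C)C(C)(C)C)cc2O1 | intermediate
6 | 8-bromo-5,7-bis(tert-butyldimethylsilyloxy)-2,2-dimethylchroman | CC1(C)CCc2c(O[Si](C)(C)C(C)(C)C)cc(O[Si](C)(C)C(C)(C)C)c(Br)c2O1 | intermediate
7 | 8-lithio-5,7-bis(tert-butyldimethylsilyloxy)-2,2-dimethylchroman | CC1(C)CCc2c(O[Si](C)(C)C(C)(C)C)cc(O[Si](C)(C)C(C)(C)C)c([Li])c2O1 | intermediate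
8 | 5,7-bis(tert-butyldimethylsilyloxy)-2,2-dimethylchroman-8-carbaldehyde | CC1(C)CCc2c(O[Si](C)(C)C(C)(C)C)cc(O[Si](C)(C)C(C)(C)C)c(C=O)c2O1 | intermediate
9 | [5,7-bis(tert-butyldimethylsilyloxy)-2,2-dimethylchroman-8-yl]methanol | CC1(C)CCc2c(O[Si](C)(C)C(C)(C)C)cc(O[Si](C)(C)C(C)(C)C)c(CO)c2O1 | intermediate
10 | 2-iodo-5-methoxyphenol | COc1ccc(I)c(O)c1 | starting material
11 | 8-[(2-iodo-5-methoxyphenoxy)methyl]-5,7-bis(tert-butyldimethylsilyloxy)-2,2-dimethylchroman | COc1ccc(I)c(OCc2c(O[Si](C)(C)C(C)(C)C)cc(O[Si](C)(C)C(C)(C)C)c3CCC(C)(C)Oc23)c1 | intermediate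
12 | ethyl diazoacetate | CCOC(=O)C=[N+]=[N-] | starting material
13 | ethyl 2-diazo-2-[2-{[5,7-bis(tert-butyldimethylsilyloxy)-2,2-dimethylchroman-8-yl]methoxy}-4-methoxyphenyl]acetate | CCOC(=O)C(=[N+]=[N-])c1ccc(OC)cc1OCc1c(O[Si](C)(C)C(C)(C)C)cc(O[Si](C)(C)C(C)(C)C)c2CCC(C)(C)Oc12 | intermediate
14 | rhodium carbene at C6a (drawn with one rhodium, ligands omitted) | CCOC(=O)C(=[Rh])c1ccc(OC)cc1OCc1c(O[Si](C)(C)C(C)(C)C)cc(O[Si](C)(C)C(C)(C)C)c2CCC(C)(C)Oc12 | intermediate
15 | ethyl (2S,3R)-2-[5,7-bis(tert-butyldimethylsilyloxy)-2,2-dimethylchroman-8-yl]-6-methoxy-2,3-dihydrobenzofuran-3-carboxylate | COc1ccc2c(c1)O[C@H](c3c(O[Si](C)(C)C(C)(C)C)cc(O[Si](C)(C)C(C)(C)C)c4CCC(C)(C)Oc34)[C@@H]2C(=O)OCC | intermediate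
16 | {(2S,3S)-2-[5,7-bis(tert-butyldimethylsilyloxy)-2,2-dimethylchroman-8-yl]-6-methoxy-2,3-dihydrobenzofuran-3-yl}methanol | COc1ccc2c(c1)O[C@H](c3c(O[Si](C)(C)C(C)(C)C)cc(O[Si](C)(C)C(C)(C)C)c4CCC(C)(C)Oc34)[C@@H]2CO | intermediate
17 | 8-[(2S,3S)-3-(hydroxymethyl)-6-methoxy-2,3-dihydrobenzofuran-2-yl]-2,2-dimethylchroman-5,7-diol | COc1ccc2c(c1)O[C@H](c3c(O)cc(O)c4CCC(C)(C)Oc34)[C@@H]2CO | intermediate
18 | (6aS,11aS)-3-hydroxy-9-methoxy-1,2-(2,2-dimethyldihydropyrano)pterocarpan, CNP0207547.1 | COc1ccc2c(c1)O[C@@H]1c3c(cc(O)c4c3OC(C)(C)CC4)OC[C@H]21 | target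

## Step count and risks

Total step count: 11. Longest linear sequence: 11 steps (1 to 18). Compounds 2, 10 and 12 enter as commercial inputs.

**Step 8.** The two ortho substituents of ring A may keep the C11a–H bond from entering the catalyst pocket in the preferred orientation. The insertion could then be slow enough for carbene dimerisation to compete. Facial selectivity at the carbene could be poor, or a long-lived oxocarbenium/enolate pair could leak to the trans isomer.

**Step 7.** Oxidative addition to the electron-rich, ortho-alkoxy iodide may be slow, and nitrogen may be lost from the palladium-bound diazo unit, which leads to carbene-type side reactions.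

Fallback: the carbon chain and the diazo group are introduced separately. It sets out from 11. Arylation of the Reformatsky reagent BrZnCH2CO2Et with Pd(dba)2/P(t-Bu)3 in THF gives the ethyl arylacetate F1. Regitz diazo transfer with 4-acetamidobenzenesulfonyl azide and DBU in MeCN then comes back to the route at 13.

**Step 4.** Aryllithium 7 may undergo anionic O-to-C silyl migration (retro-Brook rearrangement), or be protonated or butylated before it is formylated.

Fallback: the aldehyde carbon is present from the start and no organolithium is needed.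
- It sets out from isoprene 2 and commercial 2,4,6-trihydroxybenzaldehyde F2.
- Selective silylation (TBSCl, imidazole, 0 °C) of the non-chelated, most acidic para hydroxyl gives the symmetric 4-(tert-butyldimethylsilyloxy)-2,6-dihydroxybenzaldehyde F3.
- Annulation with 2 over Amberlyst 15 can only engage one of the two equivalent ring positions and its flanking free hydroxyl. It gives 5-(tert-butyldimethylsilyloxy)-7-hydroxy-2,2-dimethylchroman-8-carbaldehyde F4.
- Silylation of the remaining chelated phenol (TBSOTf, 2,6-lutidine) comes back to the route at aldehyde 8.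

## Further compounds

F1 | step 7 | ethyl 2-[2-{[5,7-bis(tert-butyldimethylsilyloxy)-2,2-dimethylchroman-8-yl]methoxy}-4-methoxyphenyl]acetate | CCOC(=O)Cc1ccc(OC)cc1OCc1c(O[Si](C)(C)C(C)(C)C)cc(O[Si](C)(C)C(C)(C)C)c2CCC(C)(C)Oc12
F2 | step 4 | 2,4,6-trihydroxybenzaldehyde | O=Cc1c(O)cc(O)cc1O
F3 | step 4 | 4-(tert-butyldimethylsilyloxy)-2,6-dihydroxybenzaldehyde | O=Cc1c(O)cc(O[Si](C)(C)C(C)(C)C)cc1O
F4 | step 4 | 5-(tert-butyldimethylsilyloxy)-7-hydroxy-2,2-dimethylchroman-8-carbaldehyde | O=Cc1c(O)cc(O[Si](C)(C)C(C)(C)C)c2CCC(C)(C)Oc12
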